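The flask is to be reckoned as a balance and not as a race, for the earlier readings stand flat from the first sample: elm gives 36.6% product at 0.500 d and 37.3% at 8.00 d, with a scatter of 0.5 percentage points.

| flask | substrate | coupling partner | remark | time |
|---|---|---|---|---|
| elm | 0.025 M | 0.025 M (fed, over 50 min) | run made earlier; the fed solution adds 0.50 times the starting volume |  |
| birch | 0.038 M | 0.025 M (fed, over 50 min) | run made earlier; the fed solution adds 0.50 times the starting volume |  |
| maple | 0.050 M | 0.050 M (fed, over 50 min) | run made earlier; the fed solution adds 0.50 times the starting volume |  |
| flask | 0.050 M | 0.0250 M (fed, over 50 min) | the fed solution adds 0.50 times the starting volume | 10 d |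

| run | time / d | product / % | intermediate / % |
|---|---|---|---|
| elm | 0.500 | 36.6 | 4.3 |
| elm | 1.67 | 38.5 | 4.5 |
| elm | 3.00 | 36.9 | 4.7 |
| elm | 4.00 | 37.6 | 4.0 |
| elm | 6.00 | 37.2 | 3.6 |
| elm | 8.00 | 37.3 | 5.2 |
| birch | 0.500 | 29.4 | 4.0 |
| birch | 1.67 | 29.7 | 4.4 |
| birch | 3.00 | 30.9 | 4.4 |
| birch | 4.00 | 30.6 | 4.7 |
| birch | 6.00 | 30.0 | 4.5 |
| birch | 8.00 | 31.1 | 4.1 |
| maple | 1.67 | 36.2 | 8.1 |
| maple | 3.00 | 35.4 | 7.5 |
| maple | 5.00 | 36.2 | 8.5 |
| maple | 6.00 | 35.6 | 8.6 |
| maple | 8.00 | 35.7 | 7.9 |

(scatter of a reading: 0.5 percentage points)

- every charge counts on the volume at the start, and the solution that is fed holds the whole dose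
- the reaction counts as stopped when no species that holds the substrate changes by six tenths of a point or more over the second half of the time

* the state of affairs at 10 d: stopped, and by what, or still going (forward and back rates have come level / it is still moving / all of the substrate has reacted / the coupling partner has run out first)
* product at 10 d, in percent of the substrate charged
* intermediate at 10 d, in percent of the substrate charged

From elm to maple both charges go up to twice their amount. Product averages 37.4% in elm against 35.8% in maple, while intermediate goes from 4.38% to 8.12%. Product therefore reads as leaving with a released group in equal amount, and the volume cancels from c(product)·c(released group)/(c(substrate)·c(coupling partner)), each c taken on the starting volume. With birch averaging 30.3% and 4.35%, this ratio reads 0.411 for elm, 0.450 for birch and 0.408 for maple. Their mean 0.423 is the reading of the exchange quotient, lower than the symmetric zero of one, at which neither side is favoured. Maple also gives c(intermediate) as 12.7 M⁻¹ times c(product) squared.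

In the first instants of the flask, the coupling partner, the limiting reagent at 0.0250 M against 0.050 M of substrate, enters over 50 min and meets substrate in excess. The middle of the run is unseen, since elm is already flat at 0.500 d, and the flask is expected to be as quick. The end of the flask is reckoned as thermodynamic control. The quotient without intermediate gives 0.0134 M product, which carries 0.00227 M intermediate. Taking that from both charges and solving again gives 0.0124 M. The reckoning for the flask is thus 24.8% product and 3.90% intermediate, with 42.5% of the coupling partner left, and forward and back rates level.

The forecast reads forward and back rates have come level, with 25.2% product, a little more than the reckoning here, and 4% intermediate: “Partner remains, so equilibrium ends the reaction.” The flask gives forward and back rates have come level, with 25.0% product and 3.94% intermediate.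

    substrate + coupling partner ⇌ intermediate (K = 7.90 M⁻¹, k = 120 M⁻¹ h⁻¹)
    intermediate ⇌ product + released group (K = 0.0530 M, k = 1.00 h⁻¹)

In the flask the relaxation half-life of intermediate with product and released group, 0.527 h for both directions together, is shorter than the time of 10 d. Up to that time the backward turnover of this step comes to 97% of the forward one. The amounts in the flask at 10.0 d give an exchange quotient of 0.419. The neighbour charged with 0.10 M of coupling partner holds 47.3% product, 38.6% substrate and 69.3% of its partner, which gives a quotient of 0.418.

(The readings stem from a simulated flask on assumed constants; scatter was added.)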